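**Plan**

1. Numbering follows the octahydronaphthalene core (ring A: C1–C4, C4a, C8a; ring B: C4a, C5–C8, C8a). Retrosynthesis: the sulfate and the dienoate (C1-vinyl plus sorbate cross-metathesis) are cut first; ring A is stripped back to a cis-fused C3 ketone (C3–Me/C3=C4 by Shapiro methylation, C2–butenyl by enolate alkenylation, C1–vinyl by cuprate addition); C1–C8a is cut by a retro-oxy-Cope to a 2-vinylbicyclo[2.2.2]octenol; last, C4a–C5 and C6–C7 are cut by a retro-Diels–Alder.
2. Forward: 2,6-dimethoxy-3-methylphenol is dearomatised to an o-quinone monoketal that takes up phenyl vinyl sulfone (traceless C5–C6), giving ring B inside a strained bicyclo[2.2.2]octenone; vinyl addition and anionic oxy-Cope close ring A cis-fused; ring A is then decorated, the ring-B enol ether is hydrolysed and reduced, the chain is extended and O7 is sulfated.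
3. Enabling feature: C3, C4, C4a, C8a, C8 and C7 are the six carbons of one arene; O7 and the C8 methyl sit on the diene C7=C8–C8a=C4a, C5–C6 carries no substituent, and the C3–C4 keto-ketal bridge stores the strain that later drives C1–C8a bond formation.
4. Stereochemistry: C4a from the resolved cycloadduct; C8a from the suprafacial oxy-Cope (cis fusion); C1 by convex-face cuprate addition; C2 anti to C1 (epimerisable, thermodynamic); C8 by kinetic enol-ether protonation anti to the C8a–C1 bond; C7 by hydride delivery anti to the C8 methyl.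

Key step: step 3

Assumption: the key cycloaddition is run on an achiral diene without absolute control, the racemic adduct is resolved directly afterwards (step 4) and every later centre is relayed from it; the target is taken in its free-acid form.

**Route**

Step 1
Reactants: 1 2,6-dimethoxyphenol
Product: 2 2-(methoxymethoxy)-1,3-dimethoxybenzene
Conditions: MOMCl, iPr2NEt, CH2Cl2, 0 °C → rt
Reagents that add atoms: chloromethyl methyl ether, COCCl
Why: O-alkylation of the phenol (acetal protection) gives a group inert to n-BuLi, so that ring lithiation is directed by a flanking methoxy group.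

Step 2
Reactants: 2 2-(methoxymethoxy)-1,3-dimethoxybenzene
Product: 5 2,6-dimethoxy-3-methylphenol, via aryllithium 3 (not isolated), via methylated MOM ether 4 (not isolated)
Conditions: n-BuLi, TMEDA, THF, 0 °C; MeI, −78 °C → rt; then HCl, MeOH, 50 °C
Reagents that add atoms: iodomethane, CI
Why: Directed ortho-metalation next to OMe (both positions ortho to the MOM ether are blocked), C-methylation and acidic acetal cleavage place the future C8 methyl beside the future C7 oxygen.

Step 3
Reactants: 5 2,6-dimethoxy-3-methylphenol; 6 phenyl vinyl sulfone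
Product: 8 racemic (1S*,4S*,7S*)-1,3,3-trimethoxy-6-methyl-7-(phenylsulfonyl)bicyclo[2.2.2]oct-5-en-2-one, via o-quinone monoketal 7 (not isolated)
Conditions: PhI(OAc)2 (slow addition), 6 (5 equiv), MeOH, 0 °C → 50 °C
Reagents that add atoms: methanol, CO
Why: PhI(OAc)2 oxidises the phenol to an aryloxy-iodane/phenoxenium species that MeOH traps at the methoxy-bearing ortho carbon remote from the methyl group, giving o-quinone monoketal 7, whose diene C7=C8–C8a=C4a undergoes a concerted suprafacial [4+2] cycloaddition with the vinyl sulfone. The closest known reaction type is the oxidative dearomatisation/intermolecular Diels–Alder reaction of masked o-benzoquinones with electron-poor alkenes. Ring B (C4a–C5–C6–C7–C8–C8a) is closed in an intermolecular [4+2] mode, both new bonds going to the diene termini, and it arises as the cyclohexene ring of a bicyclo[2.2.2]octenone whose keto-ketal bridge is C3–C4. C4a and C7 are set together on one face of the planar diene (cis-1,4, fixed by the concerted mechanism; there is no absolute control, hence step 4), and the sulfonyl-bearing carbon (expected ortho/endo) is erased in step 5. The step needs regioselective ketalisation and cross-cycloaddition in preference to dimerisation of 7; the first should be secured by the methyl group shielding the competing C–OMe carbon, the second by the excess of dienophile and by the methoxy and methyl groups on C7=C8, which make 7 a poor dienophile toward itself.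

Step 4
Reactants: 8 racemic cycloadduct
Product: 9 (1S,4S,7S)-1,3,3-trimethoxy-6-methyl-7-(phenylsulfonyl)bicyclo[2.2.2]oct-5-en-2-one
Conditions: preparative SFC, amylose tris(3,5-dimethylphenylcarbamate) phase, CO2/MeOH
Reagents that add atoms: none
Why: Resolution of the first chiral intermediate (UV-active, single diastereomer) on a chiral stationary phase; the wanted antipode, which carries the target C4a configuration, would be assigned by anomalous-dispersion X-ray analysis (sulfur).

Step 5
Reactants: 9 (1S,4S,7S)-cycloadduct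
Product: 10 (1S,4R)-1-methoxy-6-methylbicyclo[2.2.2]oct-5-en-2-one
Conditions: SmI2 (8 equiv), THF/MeOH, −78 °C; then HMPA, −78 → −20 °C
Reagents that add atoms: none
Why: SmI2 cleaves both C4–OMe bonds α to the ketone (ketyl then β-elimination through the samarium enolate; the bridgehead C7–OMe bond lies in the carbonyl plane and should survive) and, once HMPA is added, the C–SO2Ph bond (reductive desulfonylation), leaving C5–C6 as a plain ethano bridge.

Step 6
Reactants: 10 (1S,4R)-1-methoxy-6-methylbicyclo[2.2.2]oct-5-en-2-one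
Product: 11 (1S,2R,4R)-2-ethenyl-1-methoxy-6-methylbicyclo[2.2.2]oct-5-en-2-ol
Conditions: CH2=CHMgBr, CeCl3, THF, −78 °C
Reagents that add atoms: vinylmagnesium bromide, C=C[Mg]Br
Why: 1,2-Addition of the weakly basic vinylcerium reagent should occur on the ketone face syn to the C8=C8a bridge (less hindered than the ethano-bridge face), which places the vinyl group over the ring alkene as the oxy-Cope rearrangement requires.

Step 7
Reactants: 11 (1S,2R,4R)-2-ethenyl-1-methoxy-6-methylbicyclo[2.2.2]oct-5-en-2-ol
Product: 14 (4aR,8aR)-7-methoxy-8-methyl-4a,5,6,8a-tetrahydronaphthalen-3(4H)-one (target numbering), via potassium enolate 12 (not isolated), via silyl enol ether 13 (not isolated)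
Conditions: KH, 18-crown-6, THF, 0 °C → rt; TMSCl, Et3N, −78 °C; then Pd(OAc)2, MeCN, rt
Reagents that add atoms: none
Why: The anionic oxy-Cope rearrangement ([3,3], boat-like transition state enforced by the bicycle) breaks C3–C7 and forms C1–C8a suprafacially on the bridge face that carries C4, so ring A closes cis-fused with release of strain; the regiodefined enolate is silylated and dehydrogenated (Saegusa–Ito oxidation) to the C1=C2 enone.

Step 8
Reactants: 14 cis-fused enone
Product: 15 (1S,4aR,8aR)-1-ethenyl-7-methoxy-8-methyl-3-(trimethylsilyloxy)-1,4,4a,5,6,8a-hexahydronaphthalene (target numbering)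
Conditions: CH2=CHMgBr, CuBr·SMe2 (cat.), TMSCl, THF, −78 °C; Et3N
Reagents that add atoms: vinylmagnesium bromide, C=C[Mg]Br; chlorotrimethylsilane, C[Si](C)(C)Cl
Why: Copper-catalysed, TMSCl-accelerated 1,4-addition should deliver the vinyl group to C1 on the convex face of the cis-fused enone (anti to the C8a–C8 bond), and the enolate is kept as its silyl enol ether for regiospecific use.

Step 9
Reactants: 15 silyl enol ether; 16 (E)-2-bromobut-2-ene
Product: 18 (1S,2S,4aR,8aR)-2-[(2E)-but-2-en-2-yl]-1-ethenyl-7-methoxy-8-methyl-1,2,4a,5,6,8a-hexahydronaphthalen-3(4H)-one (target numbering), via tributyltin enolate 17 (not isolated)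
Conditions: Bu3SnF, PdCl2[P(o-Tol)3]2 (cat.), PhMe, 100 °C
Reagents that add atoms: none
Why: Fluoride-triggered Si→Sn exchange gives the tin enolate regiospecifically, and palladium-catalysed coupling with the 1-bromoalkene (α-alkenylation of a ketone through its tin enolate, bromide geometry retained) should place the butenyl group on C2 anti to the C1 vinyl group, which is also the thermodynamic arrangement of this epimerisable centre.

Step 10
Reactants: 18 α-butenyl ketone
Product: 19 2,4,6-triisopropylbenzenesulfonylhydrazone of 18 (C3=N)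
Conditions: 2,4,6-iPr3C6H2SO2NHNH2, THF, 4 Å MS, rt
Reagents that add atoms: 2,4,6-triisopropylbenzenesulfonohydrazide, CC(C)c1cc(C(C)C)c(S(=O)(=O)NN)c(C(C)C)c1
Why: Acid-free condensation (the ring-B enol ether is acid-labile) should give the hydrazone with the N–N bond anti to the branched C2, i.e. syn to the C4 methylene.

Step 11
Reactants: 19 trisylhydrazone
Product: 22 (1S,2S,4aS,8S,8aR)-2-[(2E)-but-2-en-2-yl]-1-ethenyl-3,8-dimethyl-1,2,4a,5,6,8a-hexahydronaphthalen-7(8H)-one (target numbering), via alkenyllithium 20 (not isolated), via methyl enol ether 21 (not isolated)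
Conditions: n-BuLi (2.2 equiv), TMEDA, THF, −78 → 0 °C; MeI, −78 °C → rt; then aq. (CO2H)2, THF, 0 °C
Reagents that add atoms: iodomethane, CI; water, O
Why: Shapiro reaction (syn-directed deprotonation at C4, loss of sulfinate and N2) gives the C3 alkenyllithium, which is methylated to install C3–Me and C3=C4 regiospecifically; mild aqueous acid then hydrolyses the ring-B methyl enol ether with kinetic C8 protonation anti to the pseudoaxial C8a–C1 bond, which sets C8.

Step 12
Reactants: 22 C7 ketone
Product: 23 (1S,2S,4aS,7R,8S,8aR)-2-[(2E)-but-2-en-2-yl]-1-ethenyl-3,8-dimethyl-1,2,4a,5,6,7,8,8a-octahydronaphthalen-7-ol (target numbering)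
Conditions: LiBH(s-Bu)3, THF, −78 °C
Reagents that add atoms: none
Why: The bulky hydride should attack C7 from the face opposite the adjacent C8 methyl group (equatorially with respect to the axial C8a–C1 bond), giving the 7,8-cis alcohol before C8 can epimerise.

Step 13
Reactants: 23 dienyl alcohol; 24 methyl (2E,4E)-hexa-2,4-dienoate
Product: 25 methyl (2E,4E)-5-[(1S,2S,4aS,7R,8S,8aR)-2-[(2E)-but-2-en-2-yl]-7-hydroxy-3,8-dimethyl-1,2,4a,5,6,7,8,8a-octahydronaphthalen-1-yl]penta-2,4-dienoate
Conditions: 24 (3 equiv), second-generation Grubbs catalyst, CH2Cl2, 40 °C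
Reagents that add atoms: none
Why: Olefin cross-metathesis at the only monosubstituted alkene of 23 with the 4,5-alkene of the sorbate (its electron-poor 2,3-alkene and the trisubstituted alkenes of 23 should not react), with loss of propene and E geometry favoured in the conjugated diene.

Step 14
Reactants: 25 hydroxy dienoate
Product: 26 sodium salt of the C7 sulfate of 25
Conditions: SO3·pyridine, pyridine, 40 °C; aq. NaHCO3
Reagents that add atoms: sulfur trioxide–pyridine complex, O=S(=O)([O-])[n+]1ccccc1; sodium hydrogencarbonate, [Na+].OC([O-])=O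
Why: O-Sulfation of the secondary alcohol with retention at C7 (the C–O bond is not touched).

Step 15
Reactants: 26 sulfate ester salt
Product: 27 (2E,4E)-5-[(1S,2S,4aS,7R,8S,8aR)-2-[(2E)-but-2-en-2-yl]-3,8-dimethyl-7-(sulfooxy)-1,2,4a,5,6,7,8,8a-octahydronaphthalen-1-yl]penta-2,4-dienoic acid
Conditions: LiOH, THF/MeOH/H2O, rt; then aq. HCl to pH 1, 0 °C, C18 desalting
Reagents that add atoms: lithium hydroxide, [Li+].[OH-]
Why: Saponification of the methyl ester (a sulfate monoester anion resists hydroxide) and cold acidification should give the target in its free-acid form.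

**Compound list**

1 | 2,6-dimethoxyphenol | COc1cccc(OC)c1O | starting material
2 | 2-(methoxymethoxy)-1,3-dimethoxybenzene | COCOc1c(OC)cccc1OC | intermediate
3 | 4-lithio derivative of 2 | COCOc1c(OC)ccc([Li])c1OC | intermediate
4 | 2-(methoxymethoxy)-1,3-dimethoxy-4-methylbenzene | COCOc1c(OC)ccc(C)c1OC | intermediate
5 | 2,6-dimethoxy-3-methylphenol | COc1ccc(C)c(OC)c1O | intermediate
6 | phenyl vinyl sulfone | C=CS(=O)(=O)c1ccccc1 | starting material
7 | 2,6,6-trimethoxy-3-methylcyclohexa-2,4-dien-1-one | COC1=C(C)C=CC(OC)(OC)C1=O | intermediate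
8 | racemic (1S*,4S*,7S*)-1,3,3-trimethoxy-6-methyl-7-(phenylsulfonyl)bicyclo[2.2.2]oct-5-en-2-one (one enantiomer drawn; sulfonyl syn to C5=C6) | COC1(OC)C(=O)[C@]2(OC)[C@@H](S(=O)(=O)c3ccccc3)C[C@H]1C=C2C | intermediate
9 | (1S,4S,7S)-1,3,3-trimethoxy-6-methyl-7-(phenylsulfonyl)bicyclo[2.2.2]oct-5-en-2-one | COC1(OC)C(=O)[C@]2(OC)[C@@H](S(=O)(=O)c3ccccc3)C[C@H]1C=C2C | intermediate
10 | (1S,4R)-1-methoxy-6-methylbicyclo[2.2.2]oct-5-en-2-one | CO[C@@]12CC[C@@H](C=C1C)CC2=O | intermediate
11 | (1S,2R,4R)-2-ethenyl-1-methoxy-6-methylbicyclo[2.2.2]oct-5-en-2-ol (vinyl syn to C5=C6) | CO[C@@]12CC[C@@H](C=C1C)C[C@@]2(O)C=C | intermediate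
12 | potassium C2=C3 enolate of the cis-fused oxy-Cope product (target numbering; C4a, C8a as in 14) | [K+].[O-]C1=CC[C@@H]2C(C)=C(OC)CC[C@@H]2C1 | intermediate
13 | trimethylsilyl enol ether of 12 | C[Si](C)(C)OC1=CC[C@@H]2C(C)=C(OC)CC[C@@H]2C1 | intermediate
14 | (4aR,8aR)-7-methoxy-8-methyl-4a,5,6,8a-tetrahydronaphthalen-3(4H)-one (target numbering; cis-fused) | O=C1C[C@H]2CCC(OC)=C(C)[C@H]2C=C1 | intermediate
15 | (1S,4aR,8aR)-1-ethenyl-7-methoxy-8-methyl-3-(trimethylsilyloxy)-1,4,4a,5,6,8a-hexahydronaphthalene (target numbering) | C[Si](C)(C)OC1=C[C@@H](C=C)[C@@H]2C(C)=C(OC)CC[C@@H]2C1 | intermediate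
16 | (E)-2-bromobut-2-ene | C/C=C(\C)Br | starting material
17 | tributyltin enolate corresponding to 15 | CCCC[Sn](CCCC)(CCCC)OC1=C[C@@H](C=C)[C@@H]2C(C)=C(OC)CC[C@@H]2C1 | intermediate
18 | (1S,2S,4aR,8aR)-2-[(2E)-but-2-en-2-yl]-1-ethenyl-7-methoxy-8-methyl-1,2,4a,5,6,8a-hexahydronaphthalen-3(4H)-one (target numbering) | C/C=C(\C)[C@H]1C(=O)C[C@H]2CCC(OC)=C(C)[C@H]2[C@@H]1C=C | intermediate
19 | 2,4,6-triisopropylbenzenesulfonylhydrazone of 18 (N–N anti to C2 expected) | C/C=C(\C)[C@H]1C(=NNS(=O)(=O)c3c(C(C)C)cc(C(C)C)cc3C(C)C)C[C@H]2CCC(OC)=C(C)[C@H]2[C@@H]1C=C | intermediate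
20 | C3-lithio C3=C4 alkene from 19 | C/C=C(\C)[C@H]1C([Li])=C[C@H]2CCC(OC)=C(C)[C@H]2[C@@H]1C=C | intermediate
21 | C3-methyl C3=C4 alkene that still carries the C7-methoxy C7=C8 enol ether (target numbering) | C/C=C(\C)[C@H]1C(C)=C[C@H]2CCC(OC)=C(C)[C@H]2[C@@H]1C=C | intermediate
22 | (1S,2S,4aS,8S,8aR)-2-[(2E)-but-2-en-2-yl]-1-ethenyl-3,8-dimethyl-1,2,4a,5,6,8a-hexahydronaphthalen-7(8H)-one (target numbering) | C/C=C(\C)[C@H]1C(C)=C[C@H]2CCC(=O)[C@@H](C)[C@H]2[C@@H]1C=C | intermediate
23 | (1S,2S,4aS,7R,8S,8aR)-2-[(2E)-but-2-en-2-yl]-1-ethenyl-3,8-dimethyl-1,2,4a,5,6,7,8,8a-octahydronaphthalen-7-ol (target numbering) | C/C=C(\C)[C@H]1C(C)=C[C@H]2CC[C@@H](O)[C@@H](C)[C@H]2[C@@H]1C=C | intermediate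
24 | methyl (2E,4E)-hexa-2,4-dienoate (methyl sorbate) | C/C=C/C=C/C(=O)OC | starting material
25 | methyl (2E,4E)-5-[(1S,2S,4aS,7R,8S,8aR)-2-[(2E)-but-2-en-2-yl]-7-hydroxy-3,8-dimethyl-1,2,4a,5,6,7,8,8a-octahydronaphthalen-1-yl]penta-2,4-dienoate | C/C=C(\C)[C@H]1C(C)=C[C@H]2CC[C@@H](O)[C@@H](C)[C@H]2[C@@H]1/C=C/C=C/C(=O)OC | intermediate
26 | sodium salt of the C7 sulfate of 25 | C/C=C(\C)[C@H]1C(C)=C[C@H]2CC[C@@H](OS(=O)(=O)[O-])[C@@H](C)[C@H]2[C@@H]1/C=C/C=C/C(=O)OC.[Na+] | intermediate
27 | (2E,4E)-5-[(1S,2S,4aS,7R,8S,8aR)-2-[(2E)-but-2-en-2-yl]-3,8-dimethyl-7-(sulfooxy)-1,2,4a,5,6,7,8,8a-octahydronaphthalen-1-yl]penta-2,4-dienoic acid | C/C=C(\C)[C@H]1C(C)=C[C@H]2CC[C@@H](OS(=O)(=O)O)[C@@H](C)[C@H]2[C@@H]1/C=C/C=C/C(=O)O | target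

**Step count and risks**

Total: 15 steps, all in one line from 1; longest linear sequence: 15 steps.

Step 9 (α-alkenylation of the tin enolate). The palladium enolate at the hindered C2 may undergo β-hydride elimination back to an enone, the tin enolate may lose its regiochemical integrity, or transmetalation may be too slow. The fallback brings the butenyl group in on the oxy-Cope nucleophile; it sets out from ketone 10 and comes back at 18. (E)-3-Methylpent-3-en-2-one is condensed with 2,4,6-triisopropylbenzenesulfonohydrazide to the hydrazone F1. A Shapiro reaction (n-BuLi, 2 equiv) gives (3E)-3-methylpenta-1,3-dien-2-yllithium F2, which adds to 10 (CeCl3) to give the dienyl carbinol F3. Anionic oxy-Cope rearrangement, TMSCl trapping to the silyl dienol ether F4 and Saegusa–Ito oxidation give the cross-conjugated dienone F5. Vinyl cuprate 1,4-addition to C1 and cold protonation of the dienolate at C2 then give 18.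

Step 3 (key dearomatisation/cycloaddition). The monoketal may dimerise faster than it adds the sulfone, methanol may attack the wrong ortho carbon, or bond formation at the fully substituted C7 may be sluggish. The fallback uses a bromine-blocked, isolable monoketal; it sets out from phenol 5 and comes back at 8. Para-bromination (NBS) gives 4-bromo-2,6-dimethoxy-3-methylphenol F6. Oxidation with PhI(OAc)2 in MeOH gives the non-dimerising bromo monoketal F7, which is isolated and heated with excess phenyl vinyl sulfone (PhMe, 110 °C) to give the bromo cycloadduct F8 (Br on C8a). Radical debromination (Bu3SnH, AIBN) returns racemic 8.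

Step 11 (Shapiro methylation and enol-ether hydrolysis). Hydrazone formation at the hindered ketone may stall without acid, the base may remove the doubly activated C2–H in competition, or C8 may epimerise during hydrolysis. The fallback replaces the hydrazone route by enolate triflation and cross-coupling; it sets out from 18 and comes back at 21. Kinetic deprotonation at C4 (KN(SiMe3)2, THF, −78 °C) and O-triflation with N-(5-chloropyridin-2-yl)triflimide give the enol triflate F9. Fe(acac)3-catalysed coupling with MeMgBr gives the methyl enol ether 21, which is hydrolysed under the conditions of step 11 to 22.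

Further compounds

F1 | step 9 | (E)-3-methylpent-3-en-2-one 2,4,6-triisopropylbenzenesulfonylhydrazone | C/C=C(\C)C(C)=NNS(=O)(=O)c1c(C(C)C)cc(C(C)C)cc1C(C)C
F2 | step 9 | (3E)-3-methylpenta-1,3-dien-2-yllithium | C/C=C(\C)C([Li])=C
F3 | step 9 | (1S,2R,4R)-1-methoxy-6-methyl-2-[(3E)-3-methylpenta-1,3-dien-2-yl]bicyclo[2.2.2]oct-5-en-2-ol | CO[C@@]12CC[C@@H](C=C1C)C[C@@]2(O)C(=C)/C(C)=C/C
F4 | step 9 | trimethylsilyl dienol ether of the C2-butenyl oxy-Cope product | C[Si](C)(C)OC1=C(/C(C)=C/C)C[C@@H]2C(C)=C(OC)CC[C@@H]2C1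
F5 | step 9 | cis-fused C2-butenyl C1=C2 enone (cross-conjugated dienone) | O=C1C[C@H]2CCC(OC)=C(C)[C@H]2C=C1/C(C)=C/C
F6 | step 3 | 4-bromo-2,6-dimethoxy-3-methylphenol | COc1cc(Br)c(C)c(OC)c1O
F7 | step 3 | 4-bromo-2,6,6-trimethoxy-3-methylcyclohexa-2,4-dien-1-one | COC1=C(C)C(Br)=CC(OC)(OC)C1=O
F8 | step 3 | racemic 5-bromo-1,3,3-trimethoxy-6-methyl-7-(phenylsulfonyl)bicyclo[2.2.2]oct-5-en-2-one | COC1(OC)C(=O)[C@]2(OC)[C@@H](S(=O)(=O)c3ccccc3)C[C@H]1C(Br)=C2C
F9 | step 11 | C3 enol triflate (C3=C4) of 18 | C/C=C(\C)[C@H]1C(OS(=O)(=O)C(F)(F)F)=C[C@H]2CCC(OC)=C(C)[C@H]2[C@@H]1C=C
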